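**Retrosynthetic overview**
- Feature: ring A of the flavanone (C4a, C5, C6, C7, C8, C8a) carries OH, CH3, OH and prenyl on C5–C8 in fixed order, and its C4a–C8a edge is the enone C=C of a 2-aryl-2,3-dihydropyran-4-one (ring C).
- Ring A is therefore annulated last onto a finished ring C: the C8–C8a, C5–C6, C7–C8 and C4a–C5 bonds come from diazo ketone 13 and siloxypropyne 17 by photo-Wolff rearrangement, [2+2], 4π opening and 6π closure, giving 22; desilylation gives 23.
- Diazo ketone 13 comes from enaminone 12 by diazo transfer; 12 comes from acid 6 (via its chloride) and enamine 10, so the diazo carbon is fixed without enolising the pyranone.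
- Acid 6 (ring C and the C2 stereocentre) comes from an asymmetric Mukaiyama aldol and cyclodehydration of 4-methoxybenzaldehyde with the bis(silyloxy)diene of ethyl 2,4-dioxopentanoate.
- Ring order: C (with the B-ring aryl from the aldehyde), then A.

Key step: step 9

Remark: in step 2 the catalyst antipode is defined by the face it must attack (Si face of the aldehyde); (S,S) is assumed from the usual Re-face preference of the (R,R)-catalyst with aromatic aldehydes and is to be confirmed on the first run.

**Step 1**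
Reactants: 1 ethyl 2,4-dioxopentanoate
Product: 2 ethyl (2Z)-2,4-bis(trimethylsilyloxy)penta-2,4-dienoate
Conditions: TMSOTf (2.3 equiv), Et3N (2.6 equiv), Et2O, 0 °C → rt; pentane extraction, used crude
Reagents that add atoms: trimethylsilyl trifluoromethanesulfonate, C[Si](C)(C)OS(=O)(=O)C(F)(F)F
Why: Double O-silylation of a 1,3-dicarbonyl compound (Simchen conditions) should work because both tautomeric mono-silyl ethers converge on the same 2,4-bis(silyloxy)diene, so the site of the first silylation and the C2=C3 geometry are of no consequence.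

**Step 2**
Reactants: 2 ethyl (2Z)-2,4-bis(trimethylsilyloxy)penta-2,4-dienoate; 3 4-methoxybenzaldehyde
Product: 5 ethyl (2S)-2-(4-methoxyphenyl)-4-oxo-3,4-dihydro-2H-pyran-6-carboxylate, via hydroxy diketo ester 4 (not isolated)
Conditions: SiCl4 (1.2 equiv), (S,S)-binaphthyldiamine bisphosphoramide (5 mol %), i-Pr2NEt (10 mol %), CH2Cl2, −78 °C; cold aq. NaHCO3, then pH 4–5, extraction; crude, TFA (2 equiv), CH2Cl2, 0 °C → rt
Reagents that add atoms: none
Why: Lewis-base-activated SiCl4 Mukaiyama aldol (Denmark type) of a methyl-ketone-derived silyl enol ether with an aromatic aldehyde, in which the terminal CH2 of 2 should add to the Si face of the catalyst-bound aldehyde and so set C2 as (S); acid then closes the δ-hydroxy-2,4-diketo ester through its hemiketal and dehydrates it to the dihydropyranone without breaking the benzylic C–O bond.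

**Step 3**
Reactants: 5 ethyl (2S)-2-(4-methoxyphenyl)-4-oxo-3,4-dihydro-2H-pyran-6-carboxylate
Product: 6 (2S)-2-(4-methoxyphenyl)-4-oxo-3,4-dihydro-2H-pyran-6-carboxylic acid
Conditions: Me3SnOH (4 equiv), ClCH2CH2Cl, 60 °C; 1 M HCl wash
Reagents that add atoms: trimethyltin hydroxide, C[Sn](C)(C)O
Why: Trimethyltin hydroxide ester cleavage should hydrolyse this activated ester (an α-alkoxy acrylate conjugated to the ketone) under nearly neutral conditions, which avoids C3 deprotonation and the retro-oxa-Michael ring opening that would erode the C2 centre.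

**Step 4**
Reactants: 7 5-bromo-2-methylpent-2-ene
Product: 9 5-methylhex-4-enal, via homoprenylmagnesium bromide 8 (not isolated)
Conditions: Mg, I2 (cat.), THF, 35 °C; DMF, 0 °C; 1 M HCl, 0 °C
Reagents that add atoms: N,N-dimethylformamide, CN(C)C=O
Why: Bouveault aldehyde synthesis, in which the Grignard reagent adds once to DMF and the stable hemiaminal salt releases the aldehyde only on acidic work-up.

**Step 5**
Reactants: 9 5-methylhex-4-enal
Product: 10 4-[(1E)-5-methylhexa-1,4-dien-1-yl]morpholine
Conditions: morpholine (2.2 equiv), K2CO3, 0 °C → rt; filtration; distillation under reduced pressure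
Reagents that add atoms: morpholine, C1COCCN1
Why: Enamine formation from an α-unbranched aldehyde through the aminal (Mannich–Davidsen procedure), which loses one morpholine on distillation to give the (E)-enamine.

**Step 6**
Reactants: 6 (2S)-2-(4-methoxyphenyl)-4-oxo-3,4-dihydro-2H-pyran-6-carboxylic acid; 10 4-[(1E)-5-methylhexa-1,4-dien-1-yl]morpholine
Product: 12 (2S)-2-(4-methoxyphenyl)-6-[(2E)-5-methyl-2-(morpholin-4-ylmethylidene)hex-4-enoyl]-2,3-dihydro-4H-pyran-4-one, via acid chloride 11 (not isolated)
Conditions: 1-chloro-N,N,2-trimethylprop-1-en-1-amine (1.2 equiv), CH2Cl2, 0 °C → rt; then 10 (1.3 equiv), Et3N (1.5 equiv), CH2Cl2, −20 → 0 °C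
Reagents that add atoms: none
Why: Stork C-acylation of an aldehyde enamine by an acid chloride made under neutral conditions (Ghosez reagent) should give the push–pull enaminone, and it fixes the prenyl-bearing carbon as the future diazo carbon without any enolate of the two-ketone pyranone being formed.

**Step 7**
Reactants: 12 (2S)-2-(4-methoxyphenyl)-6-[(2E)-5-methyl-2-(morpholin-4-ylmethylidene)hex-4-enoyl]-2,3-dihydro-4H-pyran-4-one
Product: 13 (2S)-6-(2-diazo-5-methylhex-4-enoyl)-2-(4-methoxyphenyl)-2,3-dihydro-4H-pyran-4-one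
Conditions: TsN3 (1.5 equiv), MeCN, rt, dark
Reagents that add atoms: 4-methylbenzenesulfonyl azide, Cc1ccc(cc1)S(=O)(=O)N=[N+]=[N-]
Why: Diazo transfer to an enaminone, in which [3+2] cycloaddition of the sulfonyl azide to the enamine C=C and cycloreversion of the triazoline release the α-diazo ketone and an N-sulfonylformamidine without added base, so C3–H and the C2 centre are not exposed to enolate chemistry.

**Step 8**
Reactants: 14 propyne
Product: 17 triisopropyl(prop-1-yn-1-yloxy)silane, via prop-1-ynyllithium 15 (not isolated), via lithium prop-1-yn-1-olate 16 (not isolated)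
Conditions: n-BuLi, THF, −78 °C; LiOOt-Bu (from t-BuOOH, LiHMDS, THF, −78 °C), −78 → 0 °C; TIPSOTf, −78 °C → rt
Reagents that add atoms: tert-butyl hydroperoxide, CC(C)(C)OO; triisopropylsilyl trifluoromethanesulfonate, CC(C)[Si](OS(=O)(=O)C(F)(F)F)(C(C)C)C(C)C
Why: Julia oxidation of a lithium acetylide with lithium tert-butyl peroxide gives the ynolate, which the bulky silyl triflate should trap on oxygen to give the siloxyalkyne.

**Step 9**
Reactants: 13 (2S)-6-(2-diazo-5-methylhex-4-enoyl)-2-(4-methoxyphenyl)-2,3-dihydro-4H-pyran-4-one; 17 triisopropyl(prop-1-yn-1-yloxy)silane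
Product: 22 (2S)-5-hydroxy-2-(4-methoxyphenyl)-6-methyl-8-(3-methylbut-2-en-1-yl)-7-(triisopropylsilyloxy)-2,3-dihydro-4H-chromen-4-one, via vinylketene 18 (not isolated), via vinylcyclobutenone 19 (not isolated), via dienylketene 20 (not isolated), via cyclohexadienone 21 (not isolated)
Conditions: 17 (2 equiv), degassed ClCH2CH2Cl (0.05 M), hν (365 nm LEDs or Pyrex-filtered medium-pressure Hg lamp), rt; then 80 °C
Reagents that add atoms: none
Why: Excitation of the diazo ketone expels N2 and the pyranon-6-yl group migrates to the diazo carbon (Wolff rearrangement, C8–C8a) to give vinylketene 18, whose electrophilic ketene carbon is attacked by the methyl-bearing carbon of the siloxyalkyne in a [2+2] cycloaddition (C5–C6 and C7–C8) to give cyclobutenone 19. Light or the 80 °C stage then drives reversible 4π electrocyclic opening to dienylketene 20, and ring A closes by thermal disrotatory 6π electrocyclisation of the ketene carbon onto pyranone C5 (C4a–C5); dienone 21, with C4a–H between two carbonyls, should enolise at once to the C5 phenol chelated to the C4 ketone. The closest known reaction type is the Danheiser benzannulation of α′-diazo enones with siloxyalkynes through a photochemical Wolff rearrangement. No stereocentre is created, the quaternary carbon of 19 is transient, and the base-labile C2 centre is a spectator because the cascade uses neither acid nor base. The selectivity needed is regiochemical: the polarisation of the ynol ether (nucleophilic at the carbon remote from oxygen) puts methyl next to the new phenol and silyloxy at C7, the prenyl group sits on the former diazo carbon and can only end at C8, and pyranone C5–H is the only terminus for the 6π closure. Because cyclobutenone opening is reversible, either sense of rotation at its quaternary carbon should funnel to the one dienylketene geometry that can cyclise.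

**Step 10**
Reactants: 22 (2S)-5-hydroxy-2-(4-methoxyphenyl)-6-methyl-8-(3-methylbut-2-en-1-yl)-7-(triisopropylsilyloxy)-2,3-dihydro-4H-chromen-4-one
Product: 23 (2S)-5,7-dihydroxy-2-(4-methoxyphenyl)-6-methyl-8-(3-methylbut-2-en-1-yl)-2,3-dihydro-4H-chromen-4-one
Conditions: TBAF (1.2 equiv), AcOH (1.5 equiv), THF, 0 °C
Reagents that add atoms: none
Why: Fluoride cleavage of an aryl silyl ether, buffered with acetic acid so that neither retro-oxa-Michael opening of the flavanone (racemisation through the chalcone) nor cyclisation of the 7-OH onto the prenyl group should set in.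

**Compound list**
1 | ethyl 2,4-dioxopentanoate | CCOC(=O)C(=O)CC(C)=O | starting material
2 | ethyl (2Z)-2,4-bis(trimethylsilyloxy)penta-2,4-dienoate | CCOC(=O)/C(O[Si](C)(C)C)=C/C(=C)O[Si](C)(C)C | intermediate
3 | 4-methoxybenzaldehyde | COc1ccc(C=O)cc1 | starting material
4 | ethyl (6S)-6-hydroxy-6-(4-methoxyphenyl)-2,4-dioxohexanoate (in equilibrium with its enol and cyclic hemiketal) | COc1ccc([C@@H](O)CC(=O)CC(=O)C(=O)OCC)cc1 | intermediate
5 | ethyl (2S)-2-(4-methoxyphenyl)-4-oxo-3,4-dihydro-2H-pyran-6-carboxylate | COc1ccc([C@@H]2CC(=O)C=C(C(=O)OCC)O2)cc1 | intermediate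
6 | (2S)-2-(4-methoxyphenyl)-4-oxo-3,4-dihydro-2H-pyran-6-carboxylic acid | COc1ccc([C@@H]2CC(=O)C=C(C(=O)O)O2)cc1 | intermediate
7 | 5-bromo-2-methylpent-2-ene | CC(C)=CCCBr | starting material
8 | (4-methylpent-3-en-1-yl)magnesium bromide | CC(C)=CCC[Mg]Br | intermediate
9 | 5-methylhex-4-enal | CC(C)=CCCC=O | intermediate
10 | 4-[(1E)-5-methylhexa-1,4-dien-1-yl]morpholine | CC(C)=CC/C=C/N1CCOCC1 | intermediate
11 | (2S)-2-(4-methoxyphenyl)-4-oxo-3,4-dihydro-2H-pyran-6-carbonyl chloride | COc1ccc([C@@H]2CC(=O)C=C(C(Cl)=O)O2)cc1 | intermediate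
12 | (2S)-2-(4-methoxyphenyl)-6-[(2E)-5-methyl-2-(morpholin-4-ylmethylidene)hex-4-enoyl]-2,3-dihydro-4H-pyran-4-one | COc1ccc([C@@H]2CC(=O)C=C(C(=O)/C(CC=C(C)C)=C/N3CCOCC3)O2)cc1 | intermediate
13 | (2S)-6-(2-diazo-5-methylhex-4-enoyl)-2-(4-methoxyphenyl)-2,3-dihydro-4H-pyran-4-one | COc1ccc([C@@H]2CC(=O)C=C(C(=O)C(=[N+]=[N-])CC=C(C)C)O2)cc1 | intermediate
14 | propyne | CC#C | starting material
15 | prop-1-ynyllithium | [Li]C#CC | intermediate
16 | lithium prop-1-yn-1-olate | [Li+].[O-]C#CC | intermediate
17 | triisopropyl(prop-1-yn-1-yloxy)silane (1-(triisopropylsilyloxy)prop-1-yne) | CC#CO[Si](C(C)C)(C(C)C)C(C)C | intermediate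
18 | (2S)-2-(4-methoxyphenyl)-6-(5-methyl-1-oxohexa-1,4-dien-2-yl)-2,3-dihydro-4H-pyran-4-one (vinylketene) | COc1ccc([C@@H]2CC(=O)C=C(C(=C=O)CC=C(C)C)O2)cc1 | intermediate
19 | (2S)-2-(4-methoxyphenyl)-6-[3-methyl-1-(3-methylbut-2-enyl)-4-oxo-2-(triisopropylsilyloxy)cyclobut-2-en-1-yl]-2,3-dihydro-4H-pyran-4-one (both epimers at the quaternary carbon) | COc1ccc([C@@H]2CC(=O)C=C(C3(CC=C(C)C)C(=O)C(C)=C3O[Si](C(C)C)(C(C)C)C(C)C)O2)cc1 | intermediate
20 | (2S)-6-[2,7-dimethyl-1-oxo-3-(triisopropylsilyloxy)octa-1,3,6-trien-4-yl]-2-(4-methoxyphenyl)-2,3-dihydro-4H-pyran-4-one (dienylketene; reactive isomer has the pyranonyl group cis to the ketenyl group) | COc1ccc([C@@H]2CC(=O)C=C(C(CC=C(C)C)=C(O[Si](C(C)C)(C(C)C)C(C)C)C(C)=C=O)O2)cc1 | intermediate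
21 | (2S)-2-(4-methoxyphenyl)-6-methyl-8-(3-methylbut-2-enyl)-7-(triisopropylsilyloxy)-2,3-dihydro-4H-chromene-4,5(4aH)-dione | COc1ccc([C@@H]2CC(=O)C3C(=O)C(C)=C(O[Si](C(C)C)(C(C)C)C(C)C)C(CC=C(C)C)=C3O2)cc1 | intermediate
22 | (2S)-5-hydroxy-2-(4-methoxyphenyl)-6-methyl-8-(3-methylbut-2-en-1-yl)-7-(triisopropylsilyloxy)-2,3-dihydro-4H-chromen-4-one | COc1ccc([C@@H]2CC(=O)c3c(O)c(C)c(O[Si](C(C)C)(C(C)C)C(C)C)c(CC=C(C)C)c3O2)cc1 | intermediate
23 | (2S)-5,7-dihydroxy-2-(4-methoxyphenyl)-6-methyl-8-(3-methylbut-2-en-1-yl)-2,3-dihydro-4H-chromen-4-one | COc1ccc([C@@H]2CC(=O)c3c(O)c(C)c(O)c(CC=C(C)C)c3O2)cc1 | target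

**Step count**
Total steps: 10. Longest linear sequence: 7 steps (steps 1, 2, 3, 6, 7, 9, 10, from ethyl 2,4-dioxopentanoate).

**Steps most likely to fail**

Step 9. After loss of nitrogen the acyl carbene may undergo 1,2-hydrogen shift from the allylic CH2 faster than the pyranonyl group migrates, giving a dienone and no ketene; the excited ene-dione chromophore may also enter enone photocycloadditions. A direct [4+2] of the vinylketene with the alkyne would be harmless, since its isomeric mono-silyl ether gives the same diol in step 10. The fallback moves the prenyl group off the diazo carbon, sets out from 11 and 17, and returns at 23. Acid chloride 11, made as in step 6, would be treated with TMSCHN2 (MeCN–THF, 0 °C) to give (2S)-6-(2-diazoacetyl)-2-(4-methoxyphenyl)-2,3-dihydro-4H-pyran-4-one F1, a diazo ketone with no α-alkyl group and hence no hydrogen-shift channel. Irradiation with 17 and heating as in step 9 should give (2S)-5-hydroxy-2-(4-methoxyphenyl)-6-methyl-7-(triisopropylsilyloxy)-2,3-dihydro-4H-chromen-4-one F2. Buffered TBAF would give (2S)-5,7-dihydroxy-2-(4-methoxyphenyl)-6-methyl-2,3-dihydro-4H-chromen-4-one F3. Its only non-chelated phenol would be etherified with tert-butyl 2-methylbut-3-en-2-yl carbonate and Pd(PPh3)4 (THF, 0 °C) to give (2S)-5-hydroxy-2-(4-methoxyphenyl)-6-methyl-7-(2-methylbut-3-en-2-yloxy)-2,3-dihydro-4H-chromen-4-one F4. An aromatic Claisen rearrangement (Eu(fod)3, CHCl3, 60 °C) should then deliver the allyl unit, inverted to the prenyl form, to C8, the only free ortho position, giving 23.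

Step 2. The ester-deactivated dienol ether may add too slowly to the electron-rich aldehyde, or with poor facial selectivity. The fallback sets the stereocentre on a simpler nucleophile and adds the oxalyl unit afterwards; it sets out from 3 and returns at 5. A direct enamine-catalysed aldol of 3 with acetone under a D-proline-derived prolinamide (the L-series attacks the Re face, so the D-series should give the S alcohol) would give (4S)-4-hydroxy-4-(4-methoxyphenyl)butan-2-one F5. Silylation (TBSCl, imidazole, DMF) would give (4S)-4-(tert-butyldimethylsilyloxy)-4-(4-methoxyphenyl)butan-2-one F6. Kinetic enolisation of the methyl group (LiHMDS, THF, −78 °C) and Claisen condensation with diethyl oxalate would give ethyl (6S)-6-(tert-butyldimethylsilyloxy)-6-(4-methoxyphenyl)-2,4-dioxohexanoate F7. Aqueous HF in MeCN (0 °C → rt) should remove the silyl group and cyclodehydrate the product to 5.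

Step 6. The enamine may be acylated on nitrogen or add in conjugate fashion to C6 of the acid chloride, so that C-acylation does not go cleanly. The fallback forms the ketone first and activates its methylene afterwards; it sets out from 8 and 11 and returns at 13. Transmetalation of 8 with ZnBr2 (THF, 0 °C) would give (4-methylpent-3-en-1-yl)zinc bromide F8. Negishi acylation with 11 (Pd(PPh3)4 cat., THF, 0 °C → rt), which tolerates the ring ketone, would give (2S)-2-(4-methoxyphenyl)-6-(5-methylhex-4-enoyl)-2,3-dihydro-4H-pyran-4-one F9. tert-Butoxybis(dimethylamino)methane (toluene, 50 °C) should condense at the side-chain methylene, which is α to the electron-poor ene-dione ketone and more acidic than C3–H2 of the vinylogous ester, to give (2S)-6-[(2E)-2-(dimethylaminomethylidene)-5-methylhex-4-enoyl]-2-(4-methoxyphenyl)-2,3-dihydro-4H-pyran-4-one F10. Diazo transfer with TsN3 as in step 7 would give 13.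

**Further compounds**
F1 | step 9 | (2S)-6-(2-diazoacetyl)-2-(4-methoxyphenyl)-2,3-dihydro-4H-pyran-4-one | COc1ccc([C@@H]2CC(=O)C=C(C(=O)C=[N+]=[N-])O2)cc1
F2 | step 9 | (2S)-5-hydroxy-2-(4-methoxyphenyl)-6-methyl-7-(triisopropylsilyloxy)-2,3-dihydro-4H-chromen-4-one | COc1ccc([C@@H]2CC(=O)c3c(O)c(C)c(O[Si](C(C)C)(C(C)C)C(C)C)cc3O2)cc1
F3 | step 9 | (2S)-5,7-dihydroxy-2-(4-methoxyphenyl)-6-methyl-2,3-dihydro-4H-chromen-4-one | COc1ccc([C@@H]2CC(=O)c3c(O)c(C)c(O)cc3O2)cc1
F4 | step 9 | (2S)-5-hydroxy-2-(4-methoxyphenyl)-6-methyl-7-(2-methylbut-3-en-2-yloxy)-2,3-dihydro-4H-chromen-4-one | COc1ccc([C@@H]2CC(=O)c3c(O)c(C)c(OC(C)(C)C=C)cc3O2)cc1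
F5 | step 2 | (4S)-4-hydroxy-4-(4-methoxyphenyl)butan-2-one | COc1ccc([C@@H](O)CC(C)=O)cc1
F6 | step 2 | (4S)-4-(tert-butyldimethylsilyloxy)-4-(4-methoxyphenyl)butan-2-one | COc1ccc([C@@H](O[Si](C)(C)C(C)(C)C)CC(C)=O)cc1
F7 | step 2 | ethyl (6S)-6-(tert-butyldimethylsilyloxy)-6-(4-methoxyphenyl)-2,4-dioxohexanoate | COc1ccc([C@@H](O[Si](C)(C)C(C)(C)C)CC(=O)CC(=O)C(=O)OCC)cc1
F8 | step 6 | (4-methylpent-3-en-1-yl)zinc bromide | CC(C)=CCC[Zn]Br
F9 | step 6 | (2S)-2-(4-methoxyphenyl)-6-(5-methylhex-4-enoyl)-2,3-dihydro-4H-pyran-4-one | COc1ccc([C@@H]2CC(=O)C=C(C(=O)CCC=C(C)C)O2)cc1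
F10 | step 6 | (2S)-6-[(2E)-2-(dimethylaminomethylidene)-5-methylhex-4-enoyl]-2-(4-methoxyphenyl)-2,3-dihydro-4H-pyran-4-one | COc1ccc([C@@H]2CC(=O)C=C(C(=O)/C(CC=C(C)C)=C/N(C)C)O2)cc1
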